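**Strategy.** The route rests on cutting the C2–aryl bond and the C1–CH3 bond of cyclohexene ring C (C1 = quaternary carbon bearing methyl and the styryl carbon; C2 = CH bound to C8 of coumarin B; alkene C3=C4, methyl on C4). C2 and C1 are the β- and α-carbons of a cyclohexa-1,3-diene-1-carboxylate in which C3=C4 already exists. One operation, a rhodium/(S)-BINAP conjugate arylation with a masked-phenol arylzinc followed by methylation of the trapped enolate, sets both stereocentres. The precursor is achiral methyl 4-methylcyclohexa-1,3-diene-1-carboxylate. The ester carbon then becomes the styryl carbon (Wittig, then Heck with 8-iodo-7-methoxycoumarin), and the masked phenol is annulated to coumarin B.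

Key step: step 6

Remark on numbering: ring C is numbered C1 (quaternary), C2 (aryl-bearing CH), C3=C4 (methyl on C4), C5, C6. The key-step ester is therefore a 2-aryl-1,4-dimethylcyclohex-3-ene-1-carboxylate, with the alkene carbon C3 bonded directly to the aryl-bearing C2.

Assumption: (S)-BINAP is assigned by analogy with rhodium/BINAP arylation of (E)-enoates, where the aryl group goes to the si face of the α-carbon. If the dienoate responds in the opposite sense, (R)-BINAP is used.

Step 1
Reactants: 1 4-methylcyclohex-3-ene-1-carboxylic acid (racemic)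
Product: 2 methyl 4-methylcyclohex-3-ene-1-carboxylate (racemic)
Conditions: MeI, K2CO3, DMF, 20 °C
Reagents that add atoms: iodomethane, CI
Why: SN2 O-alkylation of the potassium carboxylate (esterification) uses no acid, so the trisubstituted alkene is untouched.

Step 2
Reactants: 2 methyl 4-methylcyclohex-3-ene-1-carboxylate
Product: 4 methyl 4-methyl-1-(phenylselanyl)cyclohex-3-ene-1-carboxylate (racemic), via lithium enolate 3 (not isolated)
Conditions: LiN(i-Pr)2, THF, −78 °C; PhSeBr, −78 → 0 °C
Reagents that add atoms: benzeneselenenyl bromide, Br[Se]c1ccccc1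
Why: Enolate α-selenenylation at the only α-carbon; the new stereocentre is formed as a racemate and is removed in step 3.

Step 3
Reactants: 4 methyl 4-methyl-1-(phenylselanyl)cyclohex-3-ene-1-carboxylate
Product: 6 methyl 4-methylcyclohexa-1,3-diene-1-carboxylate (achiral), via selenoxide 5 (not isolated)
Conditions: 30 % H2O2 (excess), pyridine, CH2Cl2, 0 → 20 °C; product kept cold under argon
Reagents that add atoms: none
Why: Selenide oxidation and selenoxide syn-elimination should take the allylic C2 hydrogen in preference and give the conjugated dienoate, with pyridine buffering the selenium acid so that the diene is neither epoxidised nor aromatised.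

Step 4
Reactants: 7 3-methoxyphenol
Product: 8 1-methoxy-3-(methoxymethoxy)benzene
Conditions: MeOCH2Cl, i-Pr2NEt, CH2Cl2, 0 → 20 °C
Reagents that add atoms: chloromethyl methyl ether, COCCl
Why: Williamson-type O-alkylation gives a base-stable acetal that also directs the metalation in step 5.

Step 5
Reactants: 8 1-methoxy-3-(methoxymethoxy)benzene
Product: 10 [2-methoxy-6-(methoxymethoxy)phenyl]zinc chloride (THF solution, used directly), via aryllithium 9 (not isolated)
Conditions: n-BuLi, THF, 0 → 20 °C; ZnCl2 (THF), 0 → 20 °C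
Reagents that add atoms: zinc chloride, Cl[Zn]Cl
Why: Directed ortho-metalation occurs at the carbon flanked by both oxygen substituents, and lithium-to-zinc transmetalation gives the mild aryl donor needed for step 6.

Step 6
Reactants: 6 methyl 4-methylcyclohexa-1,3-diene-1-carboxylate; 10 [2-methoxy-6-(methoxymethoxy)phenyl]zinc chloride
Product: 13 methyl (1S,2S)-2-[2-methoxy-6-(methoxymethoxy)phenyl]-1,4-dimethylcyclohex-3-ene-1-carboxylate (aryl cis to CO2Me, C1-methyl trans to aryl), via silyl ketene acetal 11 (not isolated), via lithium enolate 12 (not isolated)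
Conditions: 10 (1.6 equiv), [RhCl((S)-BINAP)]2 (2.5 mol %), Me3SiCl, THF, 20–40 °C; evaporate, pentane, filter under Ar; MeLi, THF, 0 °C; MeI, DMPU, −78 → 0 °C
Reagents that add atoms: iodomethane, CI
Why: Zinc-to-rhodium transmetalation gives an aryl complex of monovalent rhodium carrying (S)-BINAP, which adds syn across the C1=C2 alkene of 6 with aryl to C2; Me3SiCl silylates the resulting oxa-π-allyl rhodium to ketene acetal 11 and regenerates the chlororhodium catalyst, after which MeLi liberates lithium enolate 12 (Me4Si is lost) and MeI alkylates it at C1. The closest known reaction type is the rhodium/BINAP-catalysed asymmetric 1,4-addition of arylzinc chlorides to unsaturated carbonyl compounds in the presence of Me3SiCl, combined with the standard regeneration and C-alkylation of a lithium enolate from its silyl derivative. No ring is closed. C2 is set by the catalyst, the BINAP ligand differentiating the two faces of the coordinated C1=C2 bond; C1 is set by the substrate, because the C2 aryl group sits pseudoaxial to escape allylic 1,3-strain with the exocyclic enolate and blocks its own face, so methyl enters trans to it and the ester ends cis to the aryl group. The step needs 1,4- over 1,6-regioselectivity, secured by the methyl group on the δ-carbon C4 (insertion there would have to create a quaternary centre, whereas the β-carbon C2 is a CH), and C- over O-alkylation, secured by the lithium counter-ion and the soft electrophile MeI.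

Step 7
Reactants: 13 methyl (1S,2S)-2-[2-methoxy-6-(methoxymethoxy)phenyl]-1,4-dimethylcyclohex-3-ene-1-carboxylate
Product: 14 [(1S,2R)-2-[2-methoxy-6-(methoxymethoxy)phenyl]-1,4-dimethylcyclohex-3-en-1-yl]methanol
Conditions: LiAlH4, THF, 0 → 65 °C
Reagents that add atoms: none
Why: Hydride reduction of the hindered ester to the neopentyl alcohol leaves acetal, aryl ether and alkene untouched and cannot epimerise the quaternary centre (the descriptor at C2 changes only through ligand priorities).

Step 8
Reactants: 14 [(1S,2R)-2-[2-methoxy-6-(methoxymethoxy)phenyl]-1,4-dimethylcyclohex-3-en-1-yl]methanol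
Product: 15 (1S,2S)-2-[2-methoxy-6-(methoxymethoxy)phenyl]-1,4-dimethylcyclohex-3-ene-1-carbaldehyde
Conditions: Dess–Martin periodinane, CH2Cl2, 0 → 20 °C
Reagents that add atoms: none
Why: Dess–Martin oxidation stops at the aldehyde, which has no α-hydrogen and so cannot enolise or epimerise.

Step 9
Reactants: 15 (1S,2S)-2-[2-methoxy-6-(methoxymethoxy)phenyl]-1,4-dimethylcyclohex-3-ene-1-carbaldehyde
Product: 16 2-[(1R,6R)-6-ethenyl-3,6-dimethylcyclohex-2-en-1-yl]-1-methoxy-3-(methoxymethoxy)benzene
Conditions: Ph3PCH3Br, KOt-Bu, THF, 0 → 50 °C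
Reagents that add atoms: methyltriphenylphosphonium bromide, C[P+](c1ccccc1)(c1ccccc1)c1ccccc1.[Br-]
Why: Wittig methylenation with the small unstabilised ylide tolerates the neopentyl aldehyde and turns the former ester carbon into the first styryl carbon.

Step 10
Reactants: 17 7-hydroxycoumarin (7-hydroxy-2H-chromen-2-one)
Product: 18 7-hydroxy-8-iodo-2H-chromen-2-one
Conditions: I2, KI, aq. NH3, 20 °C; then 1 M HCl
Reagents that add atoms: iodine, II
Why: Electrophilic aromatic iodination of the phenoxide goes to C8, the position ortho to the hydroxyl and flanked by the ring oxygen.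

Step 11
Reactants: 18 7-hydroxy-8-iodo-2H-chromen-2-one
Product: 19 8-iodo-7-methoxy-2H-chromen-2-one
Conditions: MeI, K2CO3, acetone, 56 °C
Reagents that add atoms: iodomethane, CI
Why: Williamson O-methylation of the acidic phenol under carbonate conditions leaves lactone and aryl iodide intact.

Step 12
Reactants: 16 2-[(1R,6R)-6-ethenyl-3,6-dimethylcyclohex-2-en-1-yl]-1-methoxy-3-(methoxymethoxy)benzene; 19 8-iodo-7-methoxy-2H-chromen-2-one
Product: 20 7-methoxy-8-[(E)-2-[(1R,2R)-2-[2-methoxy-6-(methoxymethoxy)phenyl]-1,4-dimethylcyclohex-3-en-1-yl]ethenyl]-2H-chromen-2-one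
Conditions: Pd(OAc)2 (10 mol %), n-Bu4NCl, NaHCO3, DMF, 85 °C
Reagents that add atoms: none
Why: In this Mizoroki–Heck reaction the aryl group adds to the unhindered terminal carbon of the vinyl group and, since the other neighbour of the palladium-bearing carbon is quaternary, β-hydride elimination can only give the (E)-styrene, while the ring alkene and the coumarin C3=C4 bond are far less reactive.

Step 13
Reactants: 20 7-methoxy-8-[(E)-2-[(1R,2R)-2-[2-methoxy-6-(methoxymethoxy)phenyl]-1,4-dimethylcyclohex-3-en-1-yl]ethenyl]-2H-chromen-2-one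
Product: 21 8-[(E)-2-[(1R,2R)-2-(2-hydroxy-6-methoxyphenyl)-1,4-dimethylcyclohex-3-en-1-yl]ethenyl]-7-methoxy-2H-chromen-2-one
Conditions: ZnBr2, n-PrSH, CH2Cl2, 0 → 20 °C (short contact time)
Reagents that add atoms: none
Why: Lewis-acid-promoted acetal cleavage with thiol capture of the methoxymethyl group avoids strong protic acid, so the freed phenol should not add across the neighbouring C3=C4 alkene of ring C.

Step 14
Reactants: 21 8-[(E)-2-[(1R,2R)-2-(2-hydroxy-6-methoxyphenyl)-1,4-dimethylcyclohex-3-en-1-yl]ethenyl]-7-methoxy-2H-chromen-2-one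
Product: 22 2-hydroxy-4-methoxy-3-[(1R,6R)-6-[(E)-2-(7-methoxy-2-oxo-2H-chromen-8-yl)ethenyl]-3,6-dimethylcyclohex-2-en-1-yl]benzaldehyde
Conditions: MgCl2, Et3N, (CH2O)n, MeCN, 80 °C
Reagents that add atoms: paraformaldehyde (as formaldehyde), C=O
Why: Magnesium-phenoxide-directed ortho-formylation (Casnati–Skattebøl) delivers formaldehyde only ortho to the hydroxyl, and the single free ortho position, para to the methoxy group, is formylated.

Step 15
Reactants: 22 2-hydroxy-4-methoxy-3-[(1R,6R)-6-[(E)-2-(7-methoxy-2-oxo-2H-chromen-8-yl)ethenyl]-3,6-dimethylcyclohex-2-en-1-yl]benzaldehyde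
Product: 24 7-methoxy-8-[(E)-2-[(1R,2R)-2-(7-methoxy-2-oxo-2H-chromen-8-yl)-1,4-dimethylcyclohex-3-en-1-yl]ethenyl]-2H-chromen-2-one (target), via acyl ylide 23 (not isolated)
Conditions: Ph3P=C=C=O, toluene, 110 °C
Reagents that add atoms: (triphenylphosphoranylidene)ketene, O=C=C=P(c1ccccc1)(c1ccccc1)c1ccccc1
Why: The phenol acylates on the ketene of the Bestmann ylide to give ester ylide 23, whose intramolecular Wittig reaction with the ortho-formyl group closes the lactone ring of coumarin B with the required cis alkene.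

**Compound list**

1 | 4-methylcyclohex-3-ene-1-carboxylic acid (racemic) | CC1=CCC(CC1)C(=O)O | starting material
2 | methyl 4-methylcyclohex-3-ene-1-carboxylate (racemic) | COC(=O)C1CCC(C)=CC1 | intermediate
3 | lithium enolate of 2, lithium methoxy(4-methylcyclohex-3-en-1-ylidene)methanolate | COC(O[Li])=C1CCC(C)=CC1 | intermediate
4 | methyl 4-methyl-1-(phenylselanyl)cyclohex-3-ene-1-carboxylate (racemic) | COC(=O)C1([Se]c2ccccc2)CCC(C)=CC1 | intermediate
5 | methyl 4-methyl-1-(phenylseleninyl)cyclohex-3-ene-1-carboxylate (selenoxide) | COC(=O)C1([Se](=O)c2ccccc2)CCC(C)=CC1 | intermediate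
6 | methyl 4-methylcyclohexa-1,3-diene-1-carboxylate | COC(=O)C1=CC=C(C)CC1 | intermediate
7 | 3-methoxyphenol | COc1cccc(O)c1 | starting material
8 | 1-methoxy-3-(methoxymethoxy)benzene | COCOc1cccc(OC)c1 | intermediate
9 | [2-methoxy-6-(methoxymethoxy)phenyl]lithium | COCOc1cccc(OC)c1[Li] | intermediate
10 | [2-methoxy-6-(methoxymethoxy)phenyl]zinc chloride | COCOc1cccc(OC)c1[Zn]Cl | intermediate
11 | trimethylsilyl ketene acetal, [methoxy[(2S)-2-[2-methoxy-6-(methoxymethoxy)phenyl]-4-methylcyclohex-3-en-1-ylidene]methoxy]trimethylsilane | COC(O[Si](C)(C)C)=C1CCC(C)=C[C@H]1c1c(OC)cccc1OCOC | intermediate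
12 | lithium enolate, lithium methoxy[(2S)-2-[2-methoxy-6-(methoxymethoxy)phenyl]-4-methylcyclohex-3-en-1-ylidene]methanolate | COC(O[Li])=C1CCC(C)=C[C@H]1c1c(OC)cccc1OCOC | intermediate
13 | methyl (1S,2S)-2-[2-methoxy-6-(methoxymethoxy)phenyl]-1,4-dimethylcyclohex-3-ene-1-carboxylate | COC(=O)[C@@]1(C)CCC(C)=C[C@H]1c1c(OC)cccc1OCOC | intermediate
14 | [(1S,2R)-2-[2-methoxy-6-(methoxymethoxy)phenyl]-1,4-dimethylcyclohex-3-en-1-yl]methanol | OC[C@@]1(C)CCC(C)=C[C@H]1c1c(OC)cccc1OCOC | intermediate
15 | (1S,2S)-2-[2-methoxy-6-(methoxymethoxy)phenyl]-1,4-dimethylcyclohex-3-ene-1-carbaldehyde | O=C[C@@]1(C)CCC(C)=C[C@H]1c1c(OC)cccc1OCOC | intermediate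
16 | 2-[(1R,6R)-6-ethenyl-3,6-dimethylcyclohex-2-en-1-yl]-1-methoxy-3-(methoxymethoxy)benzene | C=C[C@@]1(C)CCC(C)=C[C@H]1c1c(OC)cccc1OCOC | intermediate
17 | 7-hydroxycoumarin | O=c1ccc2ccc(O)cc2o1 | starting material
18 | 7-hydroxy-8-iodo-2H-chromen-2-one | O=c1ccc2ccc(O)c(I)c2o1 | intermediate
19 | 8-iodo-7-methoxy-2H-chromen-2-one | COc1ccc2ccc(=O)oc2c1I | intermediate
20 | 7-methoxy-8-[(E)-2-[(1R,2R)-2-[2-methoxy-6-(methoxymethoxy)phenyl]-1,4-dimethylcyclohex-3-en-1-yl]ethenyl]-2H-chromen-2-one | COc1ccc2ccc(=O)oc2c1/C=C/[C@@]1(C)CCC(C)=C[C@H]1c1c(OC)cccc1OCOC | intermediate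
21 | 8-[(E)-2-[(1R,2R)-2-(2-hydroxy-6-methoxyphenyl)-1,4-dimethylcyclohex-3-en-1-yl]ethenyl]-7-methoxy-2H-chromen-2-one | COc1ccc2ccc(=O)oc2c1/C=C/[C@@]1(C)CCC(C)=C[C@H]1c1c(OC)cccc1O | intermediate
22 | 2-hydroxy-4-methoxy-3-[(1R,6R)-6-[(E)-2-(7-methoxy-2-oxo-2H-chromen-8-yl)ethenyl]-3,6-dimethylcyclohex-2-en-1-yl]benzaldehyde | COc1ccc2ccc(=O)oc2c1/C=C/[C@@]1(C)CCC(C)=C[C@H]1c1c(OC)ccc(C=O)c1O | intermediate
23 | 6-formyl-3-methoxy-2-[(1R,6R)-6-[(E)-2-(7-methoxy-2-oxo-2H-chromen-8-yl)ethenyl]-3,6-dimethylcyclohex-2-en-1-yl]phenyl (triphenyl-λ5-phosphanylidene)acetate | COc1ccc2ccc(=O)oc2c1/C=C/[C@@]1(C)CCC(C)=C[C@H]1c1c(OC)ccc(C=O)c1OC(=O)C=P(c1ccccc1)(c1ccccc1)c1ccccc1 | intermediate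
24 | 7-methoxy-8-[(E)-2-[(1R,2R)-2-(7-methoxy-2-oxo-2H-chromen-8-yl)-1,4-dimethylcyclohex-3-en-1-yl]ethenyl]-2H-chromen-2-one | COc1ccc2ccc(=O)oc2c1/C=C/[C@@]1(C)CCC(C)=C[C@H]1c1c(OC)ccc2ccc(=O)oc12 | target

**Step count.** Total: 15 steps. Longest linear sequence: 11 steps (steps 1, 2, 3, 6, 7, 8, 9, 12, 13, 14, 15).

**Steps most likely to fail**

1. Step 6. The di-ortho-substituted aryl–rhodium species may insert only slowly into the trisubstituted C1=C2 alkene. Addition could stray to the δ-carbon, the enolate could be protonated before methylation, or facial control at C2 or C1 could be incomplete. Fallback (from 6, rejoining at 14): the same two bonds would be made by stoichiometric, ligand-controlled organolithium chemistry.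
   - Dienoate 6 is saponified (LiOH, THF/H2O) to 4-methylcyclohexa-1,3-diene-1-carboxylic acid F1.
   - F1 is esterified with 2,6-di-tert-butyl-4-methoxyphenol ((CF3CO)2O, toluene) to 2,6-di-tert-butyl-4-methoxyphenyl 4-methylcyclohexa-1,3-diene-1-carboxylate F2, whose bulky aryl ester blocks carbonyl attack.
   - Aryllithium 9 (made as in step 5, without ZnCl2) is complexed with one enantiomer of 1,2-dimethoxy-1,2-diphenylethane in toluene at −78 °C and adds 1,4 to F2, giving the lithium enolate F3.
   - F3 is methylated in the same flask with MeI to 2,6-di-tert-butyl-4-methoxyphenyl (1S,2S)-2-[2-methoxy-6-(methoxymethoxy)phenyl]-1,4-dimethylcyclohex-3-ene-1-carboxylate F4.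
   - LiAlH4 in THF at 65 °C cleaves F4 reductively to alcohol 14.

2. Step 12. Oxidative addition and insertion may be slow for the di-ortho-substituted iodide and the neopentyl-type alkene, leading to reductive deiodination or catalyst decomposition. Fallback (from 15, rejoining at 20): aldehyde 15 is olefinated with Cl2CHB(pin), CrCl2 and LiI in THF (Takai–Utimoto-type reaction) to the alkenylboronate 2-[(E)-2-[(1R,2R)-2-[2-methoxy-6-(methoxymethoxy)phenyl]-1,4-dimethylcyclohex-3-en-1-yl]ethenyl]-4,4,5,5-tetramethyl-1,3,2-dioxaborolane F5. Suzuki–Miyaura coupling of F5 with iodide 19 (PdCl2(dppf), K3PO4, dioxane/H2O, 80 °C) gives 20.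

3. Step 3. The syn-elimination may go partly toward C6 and give the skipped diene, the perselenium oxidant may epoxidise the product, and the diene may aromatise in air. Fallback (from 2, rejoining at 6): enolate 3 (from 2 and LiN(i-Pr)2) is brominated with CBr4 to methyl 1-bromo-4-methylcyclohex-3-ene-1-carboxylate F6. Base-induced dehydrobromination with DBU in toluene at 80 °C gives 6, and the same base should isomerise any skipped diene into conjugation.

**Further compounds**

F1 | step 6 | 4-methylcyclohexa-1,3-diene-1-carboxylic acid | OC(=O)C1=CC=C(C)CC1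
F2 | step 6 | 2,6-di-tert-butyl-4-methoxyphenyl 4-methylcyclohexa-1,3-diene-1-carboxylate | COc1cc(C(C)(C)C)c(OC(=O)C2=CC=C(C)CC2)c(C(C)(C)C)c1
F3 | step 6 | lithium enolate of the 1,4-adduct, lithium (2,6-di-tert-butyl-4-methoxyphenoxy)[(2S)-2-[2-methoxy-6-(methoxymethoxy)phenyl]-4-methylcyclohex-3-en-1-ylidene]methanolate | COc1cc(C(C)(C)C)c(OC(O[Li])=C2CCC(C)=C[C@H]2c2c(OC)cccc2OCOC)c(C(C)(C)C)c1
F4 | step 6 | 2,6-di-tert-butyl-4-methoxyphenyl (1S,2S)-2-[2-methoxy-6-(methoxymethoxy)phenyl]-1,4-dimethylcyclohex-3-ene-1-carboxylate | COc1cc(C(C)(C)C)c(OC(=O)[C@@]2(C)CCC(C)=C[C@H]2c2c(OC)cccc2OCOC)c(C(C)(C)C)c1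
F5 | step 12 | 2-[(E)-2-[(1R,2R)-2-[2-methoxy-6-(methoxymethoxy)phenyl]-1,4-dimethylcyclohex-3-en-1-yl]ethenyl]-4,4,5,5-tetramethyl-1,3,2-dioxaborolane | CC1(C)OB(/C=C/[C@@]2(C)CCC(C)=C[C@H]2c2c(OC)cccc2OCOC)OC1(C)C
F6 | step 3 | methyl 1-bromo-4-methylcyclohex-3-ene-1-carboxylate (racemic) | COC(=O)C1(Br)CCC(C)=CC1
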